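The 36-membered lactone (C1 carbonyl to C35–O) carries 1,5-related carbinols. C21 and C25 flank the C22–C24 methylenes, so both are drawn as terminal epoxides and C23 as a silyl dithiane. In one flask the lithiated dithiane opens the C15–C22 epoxide at C22, a solvent-gated 1,4-Brook shift moves silicon to O21, and the new C23 anion opens the C24–C40 epoxide at C24. This gives the C15–C40 chain with O21 and O25 differentiated. Both epoxides carry only silyl ethers (one PMB at O35), and the C15–C22 epoxide doubles as the C7–C14 unit of the acid. Esterification at O35, ring-closing metathesis at C14=C15, Raney nickel and fluoride finish the synthesis.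

Key step: step 36

Remark: locants are those of the target (C1 lactone carbonyl, C35 ring carbon on the lactone oxygen, C36–C40 side chain) and every stereocentre has the target's spatial arrangement as written in the SMILES list; 6 carries one alkene carbon beyond C15 (beyond C7 when it serves the acid) that leaves as ethene; metathesis alkenes are drawn E although their geometry is irrelevant, since both are reduced.

**Fragment A (C15–C22 epoxide, also the C7–C14 unit)**

Step 1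
Reactants: 1 (R)-epichlorohydrin
Product: 2 (2R)-1-chlorohept-6-en-2-ol
Conditions: but-3-enylmagnesium bromide, CuI (10 mol %), THF, −40 °C
Reagents that add atoms: but-3-enylmagnesium bromide, C=CCC[Mg]Br
Why: Copper-catalysed Grignard opening of a terminal epoxide occurs at the CH2 terminus (SN2), so the stereocentre of 1 (future C21) is not touched.

Step 2
Reactants: 2 (2R)-1-chlorohept-6-en-2-ol
Product: 3 (2R)-2-(pent-4-en-1-yl)oxirane
Conditions: NaOH, H2O/Et2O, rt
Reagents that add atoms: none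
Why: Intramolecular Williamson etherification (3-exo-tet displacement of chloride by the alkoxide) rebuilds the epoxide on the other side of the same stereocentre, which keeps its configuration.

Step 3
Reactants: 3 (2R)-2-(pent-4-en-1-yl)oxirane
Product: 4 4-[(2R)-oxiran-2-yl]butanal
Conditions: O3, CH2Cl2, −78 °C; then PPh3, −78 °C → rt
Reagents that add atoms: ozone, [O-][O+]=O
Why: Ozonolysis with reductive work-up cleaves the only alkene to the C17 aldehyde, and epoxides are inert to ozone and to PPh3.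

Step 4
Reactants: 4 4-[(2R)-oxiran-2-yl]butanal
Product: 5 (4R)-1-[(2R)-oxiran-2-yl]hept-6-en-4-ol
Conditions: (−)-Ipc2B(allyl) [from (+)-α-pinene], Et2O, −78 °C; then NaBO3·4H2O, H2O, 0 °C → rt
Reagents that add atoms: (−)-B-allyldiisopinocampheylborane, C=CCB([C@@H]1C[C@@H]2C[C@H]([C@H]1C)C2(C)C)[C@@H]1C[C@@H]2C[C@H]([C@H]1C)C2(C)C
Why: Brown allylation is reagent-controlled through a chair-like six-membered transition state, so this borane should deliver the (17R) alcohol, and the epoxide survives the cold addition and the mild perborate work-up.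

Step 5
Reactants: 5 (4R)-1-[(2R)-oxiran-2-yl]hept-6-en-4-ol
Product: 6 fragment A, the O17 tert-butyldimethylsilyl ether of 5
Conditions: TBSCl, imidazole, DMF, 0 °C → rt
Reagents that add atoms: tert-butyldimethylsilyl chloride, CC(C)(C)[Si](C)(C)Cl
Why: Silylation with TBSCl/imidazole needs no strong base, so the 5,6-epoxy alcohol cannot cyclise to a tetrahydropyran before O17 is capped.

**C1–C14 acid**

Step 6
Reactants: 7 (R)-citronellol
Product: 8 (3R)-1-[(4-methoxybenzyl)oxy]-3,7-dimethyloct-6-ene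
Conditions: NaH, PMBCl, Bu4NI (cat.), THF/DMF, 0 °C → rt
Reagents that add atoms: 4-methoxybenzyl chloride, COc1ccc(CCl)cc1
Why: Williamson etherification protects the C1 hydroxyl of the chiral-pool unit that supplies the C3 methyl stereocentre.

Step 7
Reactants: 8 (3R)-1-[(4-methoxybenzyl)oxy]-3,7-dimethyloct-6-ene
Product: 9 (4R)-6-[(4-methoxybenzyl)oxy]-4-methylhexanal
Conditions: O3, CH2Cl2, −78 °C (stopped at the first blue tinge); then PPh3
Reagents that add atoms: ozone, [O-][O+]=O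
Why: Ozonolysis of the electron-rich trisubstituted alkene is much faster than attack on the anisyl ring, and reductive work-up gives the C6 aldehyde.

Step 8
Reactants: 9 (4R)-6-[(4-methoxybenzyl)oxy]-4-methylhexanal
Product: 11 (2S,4S)-6-[(4-methoxybenzyl)oxy]-4-methyl-2-[(phenylamino)oxy]hexan-1-ol, via aminoxy aldehyde 10 (not isolated)
Conditions: D-proline (20 mol %), PhNO, DMSO, rt; then NaBH4, EtOH, 0 °C
Reagents that add atoms: nitrosobenzene, O=Nc1ccccc1
Why: Proline-catalysed α-aminoxylation proceeds through the enamine, with the carboxylic acid guiding nitrosobenzene to one face, so D-proline should set C5 as (2S), and in-situ borohydride reduction prevents epimerisation of the α-oxy aldehyde.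

Step 9
Reactants: 11 (2S,4S)-6-[(4-methoxybenzyl)oxy]-4-methyl-2-[(phenylamino)oxy]hexan-1-ol
Product: 12 (2S,4S)-6-[(4-methoxybenzyl)oxy]-4-methylhexane-1,2-diol
Conditions: Zn, AcOH, EtOH, rt
Reagents that add atoms: none
Why: Zinc in acetic acid reductively cleaves the weak N–O bond without touching the PMB ether.

Step 10
Reactants: 12 (2S,4S)-6-[(4-methoxybenzyl)oxy]-4-methylhexane-1,2-diol
Product: 14 (2S)-2-[(2S)-4-[(4-methoxybenzyl)oxy]-2-methylbutyl]oxirane, via primary tosylate 13 (not isolated)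
Conditions: NaH, THF, 0 °C; N-tosylimidazole, 0 °C → rt
Reagents that add atoms: none
Why: One-pot selective sulfonylation of the primary alkoxide and 3-exo-tet closure by the secondary alkoxide give the terminal epoxide with retention at C5.

Step 11
Reactants: 14 (2S)-2-[(2S)-4-[(4-methoxybenzyl)oxy]-2-methylbutyl]oxirane
Product: 15 (3S,5S)-7-[(4-methoxybenzyl)oxy]-5-methylhept-1-en-3-ol
Conditions: Me3SI, n-BuLi, THF, −10 °C → rt
Reagents that add atoms: trimethylsulfonium iodide, C[S+](C)C.[I-]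
Why: Dimethylsulfonium methylide opens the epoxide at its CH2 terminus and the sulfonium betaine eliminates dimethyl sulfide (one-carbon epoxide-to-allylic-alcohol homologation), leaving C5 untouched.

Step 12
Reactants: 15 (3S,5S)-7-[(4-methoxybenzyl)oxy]-5-methylhept-1-en-3-ol; 6 fragment A
Product: 16 C1–C14 epoxy alkene (C6=C7; 5-OH; 9-OTBS; 13,14-epoxide; 1-OPMB)
Conditions: Hoveyda–Grubbs second-generation catalyst (5 mol %), 15 (2 equiv), CH2Cl2, 40 °C
Reagents that add atoms: none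
Why: Olefin cross-metathesis between a terminal homoallylic alkene and a secondary allylic alcohol favours the cross product because the allylic alcohol homodimerises slowly, and the epoxide and silyl ether are inert.

Step 13
Reactants: 16 C1–C14 epoxy alkene
Product: 17 C1–C14 saturated epoxide (5-OH; 9-OTBS; 13,14-epoxide; 1-OPMB)
Conditions: 2-nitrobenzenesulfonylhydrazide, Et3N, CH2Cl2, rt
Reagents that add atoms: none
Why: Diimide transfers H2 to the isolated disubstituted alkene by concerted syn addition and cannot hydrogenolyse the allylic C–O bond, the epoxide or the PMB ether.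

Step 14
Reactants: 17 C1–C14 saturated epoxide
Product: 18 C1–C14 diol with the C13 vinyl carbinol (5-OH; 13-OH; 9-OTBS; 1-OPMB)
Conditions: Me3SI, n-BuLi, THF, −10 °C → rt
Reagents that add atoms: trimethylsulfonium iodide, C[S+](C)C.[I-]
Why: The same sulfonium ylide homologation as in step 11 turns the C13–C14 epoxide into the vinyl carbinol needed for ring closure, with one extra equivalent of base covering the free O5–H.

Step 15
Reactants: 18 C1–C14 diol
Product: 19 C1–C14 tris-silyl ether (O5, O9, O13 TBS; 1-OPMB)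
Conditions: TBSOTf, 2,6-lutidine, CH2Cl2, −78 → 0 °C
Reagents that add atoms: tert-butyldimethylsilyl trifluoromethanesulfonate, CC(C)(C)[Si](C)(C)OS(=O)(=O)C(F)(F)F
Why: A silyl triflate with a hindered pyridine base silylates both secondary hydroxyls (O5 and allylic O13) in one operation.

Step 16
Reactants: 19 C1–C14 tris-silyl ether
Product: 20 C1 primary alcohol (O5, O9, O13 TBS)
Conditions: DDQ, CH2Cl2/pH 7 buffer, 0 °C
Reagents that add atoms: none
Why: DDQ oxidises the electron-rich PMB ether to an oxocarbenium ion that water hydrolyses, while silyl ethers and the isolated alkene are inert.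

Step 17
Reactants: 20 C1 primary alcohol
Product: 21 C1–C14 acid (O5, O9, O13 TBS; C14=CH2)
Conditions: TEMPO (cat.), PhI(OAc)2, MeCN/H2O, rt
Reagents that add atoms: water, O
Why: Oxoammonium oxidation in wet solvent takes the primary alcohol through the aldehyde hydrate to the acid without touching the alkene, the silyl ethers or the C3 stereocentre.

**Fragment B (C24–C40 epoxide)**

Step 18
Reactants: 22 (E)-hept-2-en-1-ol
Product: 23 [(2R,3R)-3-butyloxiran-2-yl]methanol
Conditions: Ti(OiPr)4 (cat.), D-(−)-diisopropyl tartrate, t-BuOOH, 4 Å MS, CH2Cl2, −20 °C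
Reagents that add atoms: tert-butyl hydroperoxide, CC(C)(C)OO
Why: Sharpless asymmetric epoxidation with D-(−)-tartrate delivers oxygen to the face that gives the (2R,3R) epoxy alcohol (future C35 and C36).

Step 19
Reactants: 23 [(2R,3R)-3-butyloxiran-2-yl]methanol
Product: 24 (2S,3S)-3-methylheptane-1,2-diol
Conditions: AlMe3, hexane/CH2Cl2, 0 °C
Reagents that add atoms: trimethylaluminium, C[Al](C)C
Why: In this aluminium-directed epoxide opening the aluminium alkoxide delivers methyl to C3 of the epoxy alcohol (C36) with inversion, which gives the 35,36-anti 1,2-diol.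

Step 20
Reactants: 24 (2S,3S)-3-methylheptane-1,2-diol
Product: 26 (2S)-2-[(2S)-hexan-2-yl]oxirane, via primary tosylate 25 (not isolated)
Conditions: NaH, THF, 0 °C; N-tosylimidazole, 0 °C → rt
Reagents that add atoms: none
Why: Selective sulfonylation of the primary alkoxide and 3-exo-tet closure give the C34–C35 epoxide with retention at C35.

Step 21
Reactants: 26 (2S)-2-[(2S)-hexan-2-yl]oxirane
Product: 27 (4R,5S)-5-methylnon-1-en-4-ol
Conditions: vinylmagnesium bromide, CuI (10 mol %), THF, −30 °C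
Reagents that add atoms: vinylmagnesium bromide, C=C[Mg]Br
Why: Copper-catalysed Grignard opening at the CH2 terminus (C34) gives the homoallylic alcohol with C35 unchanged.

Step 22
Reactants: 27 (4R,5S)-5-methylnon-1-en-4-ol
Product: 28 (4R,5S)-4-[(4-methoxybenzyl)oxy]-5-methylnon-1-ene
Conditions: NaH, PMBCl, Bu4NI (cat.), DMF, 0 °C → rt
Reagents that add atoms: 4-methoxybenzyl chloride, COc1ccc(CCl)cc1
Why: Williamson etherification places the only oxidatively removable group of the chain on O35, the future acylation site.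

Step 23
Reactants: 28 (4R,5S)-4-[(4-methoxybenzyl)oxy]-5-methylnon-1-ene
Product: 29 (3R,4S)-3-[(4-methoxybenzyl)oxy]-4-methyloctanal
Conditions: O3, CH2Cl2, −78 °C; then PPh3
Reagents that add atoms: ozone, [O-][O+]=O
Why: Ozonolysis unmasks the C33 aldehyde, which is used at once to avoid β-elimination of the PMB ether.

Step 24
Reactants: 29 (3R,4S)-3-[(4-methoxybenzyl)oxy]-4-methyloctanal
Product: 30 (4S,6R,7S)-6-[(4-methoxybenzyl)oxy]-7-methylundec-1-en-4-ol
Conditions: (−)-Ipc2B(allyl) [from (+)-α-pinene], Et2O, −78 °C; then NaBO3·4H2O, H2O, rt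
Reagents that add atoms: (−)-B-allyldiisopinocampheylborane, C=CCB([C@@H]1C[C@@H]2C[C@H]([C@H]1C)C2(C)C)[C@@H]1C[C@@H]2C[C@H]([C@H]1C)C2(C)C
Why: This reagent-controlled Brown allylation should give the 33,35-anti alcohol, which is also the isomer favoured by 1,3-induction from the β-alkoxy group (matched case).

Step 25
Reactants: 30 (4S,6R,7S)-6-[(4-methoxybenzyl)oxy]-7-methylundec-1-en-4-ol
Product: 31 C30–C40 alkene (33-OTBS; 35-OPMB)
Conditions: TBSOTf, 2,6-lutidine, CH2Cl2, −78 °C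
Reagents that add atoms: tert-butyldimethylsilyl trifluoromethanesulfonate, CC(C)(C)[Si](C)(C)OS(=O)(=O)C(F)(F)F
Why: Standard silylation of the secondary homoallylic alcohol.

Step 26
Reactants: 31 C30–C40 alkene
Product: 32 C29–C40 aldehyde (33-OTBS; 35-OPMB)
Conditions: Rh(acac)(CO)2 (2 mol %), BIPHEPHOS (4 mol %), CO/H2 (1:1, 5 bar), THF, 60 °C
Reagents that add atoms: carbon monoxide, [C-]#[O+]
Why: Rhodium-catalysed hydroformylation with a wide-bite-angle bisphosphite is linear-selective for terminal alkenes and adds C29 as the aldehyde in one step.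

Step 27
Reactants: 32 C29–C40 aldehyde
Product: 33 C26–C40 homoallylic alcohol (29-OH; 33-OTBS; 35-OPMB)
Conditions: (+)-Ipc2B(allyl) [from (−)-α-pinene], Et2O, −78 °C; then NaBO3·4H2O, H2O, rt
Reagents that add atoms: (+)-B-allyldiisopinocampheylborane, C=CCB([C@H]1C[C@H]2C[C@@H]([C@@H]1C)C2(C)C)[C@H]1C[C@H]2C[C@@H]([C@@H]1C)C2(C)C
Why: Brown allylation of an aldehyde with no nearby stereocentre is purely reagent-controlled, and this enantiomer of the borane should give the (29S) alcohol, 1,5-anti to O33.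

Step 28
Reactants: 33 C26–C40 homoallylic alcohol
Product: 34 C26–C40 alkene (29,33-bis-OTBS; 35-OPMB)
Conditions: TBSOTf, 2,6-lutidine, CH2Cl2, −78 °C
Reagents that add atoms: tert-butyldimethylsilyl trifluoromethanesulfonate, CC(C)(C)[Si](C)(C)OS(=O)(=O)C(F)(F)F
Why: Standard silylation of the secondary homoallylic alcohol.

Step 29
Reactants: 34 C26–C40 alkene
Product: 35 C27–C40 aldehyde (29,33-bis-OTBS; 35-OPMB)
Conditions: O3, CH2Cl2, −78 °C; then PPh3
Reagents that add atoms: ozone, [O-][O+]=O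
Why: Ozonolysis with reductive work-up converts the terminal alkene into the C27 aldehyde.

Step 30
Reactants: 35 C27–C40 aldehyde
Product: 36 C24–C40 homoallylic alcohol (27-OH; 29,33-bis-OTBS; 35-OPMB)
Conditions: (−)-Ipc2B(allyl) [from (+)-α-pinene], Et2O, −78 °C; then NaBO3·4H2O, H2O, rt
Reagents that add atoms: (−)-B-allyldiisopinocampheylborane, C=CCB([C@@H]1C[C@@H]2C[C@H]([C@H]1C)C2(C)C)[C@@H]1C[C@@H]2C[C@H]([C@H]1C)C2(C)C
Why: In this Brown allylation reagent control and 1,3-anti induction from the β-silyloxy group are matched and should give the 27,29-anti alcohol.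

Step 31
Reactants: 36 C24–C40 homoallylic alcohol
Product: 37 C27 tert-butyl carbonate
Conditions: Boc2O, DMAP, MeCN, rt
Reagents that add atoms: di-tert-butyl dicarbonate, CC(C)(C)OC(=O)OC(=O)OC(C)(C)C
Why: DMAP-catalysed acylation gives the carbonate that will deliver oxygen to C25.

Step 32
Reactants: 37 C27 tert-butyl carbonate
Product: 38 cyclic iodocarbonate (O25/O27 carbonate; C24 iodide)
Conditions: IBr, toluene, −85 °C
Reagents that add atoms: iodine monobromide, IBr
Why: In the iodocarbonate cyclisation the iodonium ion of the terminal alkene is captured 6-exo by the carbonate carbonyl through a chair with both substituents equatorial, which gives the 25,27-syn cyclic carbonate with loss of the tert-butyl group.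

Step 33
Reactants: 38 cyclic iodocarbonate
Product: 39 syn epoxy alcohol (C24–C25 epoxide; 27-OH)
Conditions: K2CO3, MeOH, rt
Reagents that add atoms: none
Why: Methanolysis of the carbonate frees the C25 alkoxide, which closes the terminal epoxide by 3-exo-tet displacement of iodide with retention at C25.

Step 34
Reactants: 39 syn epoxy alcohol
Product: 40 fragment B (C24–C25 epoxide; 27,29,33-tris-OTBS; 35-OPMB)
Conditions: TBSCl, imidazole, DMF, rt
Reagents that add atoms: tert-butyldimethylsilyl chloride, CC(C)(C)[Si](C)(C)Cl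
Why: Neutral silylation caps O27 without endangering the epoxide, and any silyl shift from O29 to O27 in step 33 is harmless because both oxygens end as TBS ethers.

**Linchpin and union**

Step 35
Reactants: 41 1,3-dithiane
Product: 43 2-(tert-butyldimethylsilyl)-1,3-dithiane, via 2-lithio-1,3-dithiane 42 (not isolated)
Conditions: n-BuLi, THF, −30 °C; TBSCl, −78 °C → rt
Reagents that add atoms: tert-butyldimethylsilyl chloride, CC(C)(C)[Si](C)(C)Cl
Why: Deprotonation at C2 of the dithiane followed by C-silylation gives the linchpin.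

Step 36
Reactants: 43 2-(tert-butyldimethylsilyl)-1,3-dithiane; 6 fragment A; 40 fragment B
Product: 47 C15–C40 union product (C23 dithiane; O21 TBS; O25 H), via lithiated silyl dithiane 44 (not isolated), via lithium alkoxide 45 (not isolated), via relayed dithianyl anion 46 (not isolated)
Conditions: t-BuLi, Et2O, −78 → −45 °C; 6, Et2O, −78 → −25 °C; then 40, Et2O/HMPA, −78 °C → rt
Reagents that add atoms: none
Why: t-BuLi removes the C2 proton of 43 to give 44, which opens epoxide 6 by SN2 attack at the unhindered C22 methylene to give alkoxide 45, a species that does not rearrange in ether. Adding 40 together with HMPA triggers the 1,4-Brook rearrangement (silicon from C23 to O21), and the regenerated anion 46 opens 40 at C24, so C22–C23 and C23–C24 are formed in one flask. The closest known reaction type is the three-component anion relay coupling of 2-silyl-1,3-dithianes with two different terminal epoxides. No ring is closed and no stereocentre is created, because C21 and C25 are carried in with the epoxides and are untouched by attack at the CH2 termini. The step needs terminal regioselectivity, secured by the monosubstituted epoxides, and the order 6 before 40, secured by the solvent switch that gates the silyl shift; the silyl ethers, the PMB ether and the remote alkene are inert to both anions.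

**Endgame**

Step 37
Reactants: 47 C15–C40 union product
Product: 48 C15–C40 hexa-silyl ether (O17, O21, O25, O27, O29, O33 TBS; O35 PMB)
Conditions: TBSOTf, 2,6-lutidine, CH2Cl2, −78 → 0 °C
Reagents that add atoms: tert-butyldimethylsilyl trifluoromethanesulfonate, CC(C)(C)[Si](C)(C)OS(=O)(=O)C(F)(F)F
Why: Silylation caps the free C25 hydroxyl, and any O27-to-O25 silyl migration during step 36 converges to the same compound here.

Step 38
Reactants: 48 C15–C40 hexa-silyl ether
Product: 49 C35 alcohol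
Conditions: DDQ, CH2Cl2/pH 7 buffer, 0 °C
Reagents that add atoms: none
Why: Buffered oxidative PMB cleavage exposes O35 only, because the dialkyl thioacetal is oxidised much more slowly than the anisyl ether at 0 °C.

Step 39
Reactants: 49 C35 alcohol; 21 C1–C14 acid
Product: 51 seco ester diene (O35 acylated by C1), via mixed anhydride 50 (not isolated)
Conditions: 2,4,6-trichlorobenzoyl chloride, Et3N, toluene, rt; then 49, DMAP, toluene, rt → 40 °C
Reagents that add atoms: none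
Why: In the Yamaguchi esterification DMAP attacks the mixed anhydride at the less hindered carbonyl and the acylpyridinium acylates the hindered secondary O35–H.

Step 40
Reactants: 51 seco ester diene
Product: 52 36-membered lactone with C14=C15 and the C23 dithiane
Conditions: second-generation Grubbs catalyst (10 mol %), CH2Cl2 (1 mM), 40 °C
Reagents that add atoms: none
Why: Ring-closing metathesis at high dilution joins the only two terminal alkenes, the catalyst loading on the unhindered C15 alkene and closing onto the allylic silyl ether, and thioacetals are tolerated by this catalyst class.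

Step 41
Reactants: 52 36-membered lactone
Product: 53 saturated nona-silyl macrolactone
Conditions: Raney Ni (W-2), H2 (1 atm), EtOH, rt
Reagents that add atoms: none
Why: Raney nickel hydrogenolyses both C–S bonds (C23 becomes CH2) and hydrogenates C14=C15 in one operation, while the ester and silyl ethers are inert.

Step 42
Reactants: 53 saturated nona-silyl macrolactone
Product: 54 CNP0225459.2
Conditions: HF·pyridine, pyridine/THF, 0 °C → rt
Reagents that add atoms: none
Why: Buffered fluoride cleaves all nine silyl ethers, and the mildly acidic, non-basic medium avoids acyl migration from O35 to O33 and opening of the lactone.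

**Compound list**

1 | (R)-epichlorohydrin | ClC[C@H]1CO1 | starting material
2 | (2R)-1-chlorohept-6-en-2-ol | ClC[C@H](O)CCCC=C | intermediate
3 | (2R)-2-(pent-4-en-1-yl)oxirane | C=CCCC[C@@H]1CO1 | intermediate
4 | 4-[(2R)-oxiran-2-yl]butanal | O=CCCC[C@@H]1CO1 | intermediate
5 | (4R)-1-[(2R)-oxiran-2-yl]hept-6-en-4-ol | C=CC[C@H](O)CCC[C@@H]1CO1 | intermediate
6 | fragment A, tert-butyldimethylsilyl ether of 5 (C15–C22 epoxide, O17 TBS) | C=CC[C@H](O[Si](C)(C)C(C)(C)C)CCC[C@@H]1CO1 | intermediate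
7 | (R)-citronellol | CC(C)=CCC[C@@H](C)CCO | starting material
8 | (3R)-1-[(4-methoxybenzyl)oxy]-3,7-dimethyloct-6-ene | CC(C)=CCC[C@@H](C)CCOCc1ccc(OC)cc1 | intermediate
9 | (4R)-6-[(4-methoxybenzyl)oxy]-4-methylhexanal | O=CCC[C@@H](C)CCOCc1ccc(OC)cc1 | intermediate
10 | (2S,4S)-6-[(4-methoxybenzyl)oxy]-4-methyl-2-[(phenylamino)oxy]hexanal | O=C[C@@H](ONc1ccccc1)C[C@@H](C)CCOCc1ccc(OC)cc1 | intermediate
11 | (2S,4S)-6-[(4-methoxybenzyl)oxy]-4-methyl-2-[(phenylamino)oxy]hexan-1-ol | OC[C@@H](ONc1ccccc1)C[C@@H](C)CCOCc1ccc(OC)cc1 | intermediate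
12 | (2S,4S)-6-[(4-methoxybenzyl)oxy]-4-methylhexane-1,2-diol | OC[C@@H](O)C[C@@H](C)CCOCc1ccc(OC)cc1 | intermediate
13 | 1-O-tosylate of 12 | Cc1ccc(cc1)S(=O)(=O)OC[C@@H](O)C[C@@H](C)CCOCc1ccc(OC)cc1 | intermediate
14 | (2S)-2-[(2S)-4-[(4-methoxybenzyl)oxy]-2-methylbutyl]oxirane | C1O[C@H]1C[C@@H](C)CCOCc1ccc(OC)cc1 | intermediate
15 | (3S,5S)-7-[(4-methoxybenzyl)oxy]-5-methylhept-1-en-3-ol | C=C[C@@H](O)C[C@@H](C)CCOCc1ccc(OC)cc1 | intermediate
16 | C1–C14 epoxy alkene (C6=C7; 5-OH; 9-OTBS; 13,14-epoxide; 1-OPMB) | C1O[C@@H]1CCC[C@@H](O[Si](C)(C)C(C)(C)C)C/C=C/[C@@H](O)C[C@@H](C)CCOCc1ccc(OC)cc1 | intermediate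
17 | C1–C14 saturated epoxide (5-OH; 9-OTBS; 13,14-epoxide; 1-OPMB) | C1O[C@@H]1CCC[C@@H](O[Si](C)(C)C(C)(C)C)CCC[C@@H](O)C[C@@H](C)CCOCc1ccc(OC)cc1 | intermediate
18 | C1–C14 diol with C13 vinyl carbinol (5-OH; 13-OH; 9-OTBS; 1-OPMB) | C=C[C@H](O)CCC[C@@H](O[Si](C)(C)C(C)(C)C)CCC[C@@H](O)C[C@@H](C)CCOCc1ccc(OC)cc1 | intermediate
19 | C1–C14 tris-silyl ether (O5, O9, O13 TBS; 1-OPMB) | C=C[C@H](O[Si](C)(C)C(C)(C)C)CCC[C@@H](O[Si](C)(C)C(C)(C)C)CCC[C@@H](O[Si](C)(C)C(C)(C)C)C[C@@H](C)CCOCc1ccc(OC)cc1 | intermediate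
20 | C1 primary alcohol (O5, O9, O13 TBS) | C=C[C@H](O[Si](C)(C)C(C)(C)C)CCC[C@@H](O[Si](C)(C)C(C)(C)C)CCC[C@@H](O[Si](C)(C)C(C)(C)C)C[C@@H](C)CCO | intermediate
21 | C1–C14 acid, 5,9,13-tris(tert-butyldimethylsilyloxy)-3-methylpentadec-14-enoic acid | C=C[C@H](O[Si](C)(C)C(C)(C)C)CCC[C@@H](O[Si](C)(C)C(C)(C)C)CCC[C@@H](O[Si](C)(C)C(C)(C)C)C[C@@H](C)CC(=O)O | intermediate
22 | (E)-hept-2-en-1-ol | CCCC/C=C/CO | starting material
23 | [(2R,3R)-3-butyloxiran-2-yl]methanol | CCCC[C@H]1O[C@@H]1CO | intermediate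
24 | (2S,3S)-3-methylheptane-1,2-diol | CCCC[C@H](C)[C@H](O)CO | intermediate
25 | 1-O-tosylate of 24 | CCCC[C@H](C)[C@H](O)COS(=O)(=O)c1ccc(C)cc1 | intermediate
26 | (2S)-2-[(2S)-hexan-2-yl]oxirane | CCCC[C@H](C)[C@H]1CO1 | intermediate
27 | (4R,5S)-5-methylnon-1-en-4-ol | CCCC[C@H](C)[C@H](O)CC=C | intermediate
28 | (4R,5S)-4-[(4-methoxybenzyl)oxy]-5-methylnon-1-ene | CCCC[C@H](C)[C@H](OCc1ccc(OC)cc1)CC=C | intermediate
29 | (3R,4S)-3-[(4-methoxybenzyl)oxy]-4-methyloctanal | CCCC[C@H](C)[C@H](OCc1ccc(OC)cc1)CC=O | intermediate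
30 | (4S,6R,7S)-6-[(4-methoxybenzyl)oxy]-7-methylundec-1-en-4-ol | CCCC[C@H](C)[C@H](OCc1ccc(OC)cc1)C[C@@H](O)CC=C | intermediate
31 | C30–C40 alkene (33-OTBS; 35-OPMB) | CCCC[C@H](C)[C@H](OCc1ccc(OC)cc1)C[C@@H](O[Si](C)(C)C(C)(C)C)CC=C | intermediate
32 | C29–C40 aldehyde (33-OTBS; 35-OPMB) | CCCC[C@H](C)[C@H](OCc1ccc(OC)cc1)C[C@@H](O[Si](C)(C)C(C)(C)C)CCCC=O | intermediate
33 | C26–C40 homoallylic alcohol (29-OH; 33-OTBS; 35-OPMB) | CCCC[C@H](C)[C@H](OCc1ccc(OC)cc1)C[C@@H](O[Si](C)(C)C(C)(C)C)CCC[C@H](O)CC=C | intermediate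
34 | C26–C40 alkene (29,33-bis-OTBS; 35-OPMB) | CCCC[C@H](C)[C@H](OCc1ccc(OC)cc1)C[C@@H](O[Si](C)(C)C(C)(C)C)CCC[C@H](O[Si](C)(C)C(C)(C)C)CC=C | intermediate
35 | C27–C40 aldehyde (29,33-bis-OTBS; 35-OPMB) | CCCC[C@H](C)[C@H](OCc1ccc(OC)cc1)C[C@@H](O[Si](C)(C)C(C)(C)C)CCC[C@H](O[Si](C)(C)C(C)(C)C)CC=O | intermediate
36 | C24–C40 homoallylic alcohol (27-OH; 29,33-bis-OTBS; 35-OPMB) | CCCC[C@H](C)[C@H](OCc1ccc(OC)cc1)C[C@@H](O[Si](C)(C)C(C)(C)C)CCC[C@H](O[Si](C)(C)C(C)(C)C)C[C@@H](O)CC=C | intermediate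
37 | C27 tert-butyl carbonate of 36 | CCCC[C@H](C)[C@H](OCc1ccc(OC)cc1)C[C@@H](O[Si](C)(C)C(C)(C)C)CCC[C@H](O[Si](C)(C)C(C)(C)C)C[C@@H](OC(=O)OC(C)(C)C)CC=C | intermediate
38 | cyclic iodocarbonate (cis-4-iodomethyl-6-alkyl-1,3-dioxan-2-one across O25/O27) | CCCC[C@H](C)[C@H](OCc1ccc(OC)cc1)C[C@@H](O[Si](C)(C)C(C)(C)C)CCC[C@H](O[Si](C)(C)C(C)(C)C)C[C@@H]1C[C@H](CI)OC(=O)O1 | intermediate
39 | syn epoxy alcohol (C24–C25 epoxide; 27-OH; 29,33-bis-OTBS; 35-OPMB) | CCCC[C@H](C)[C@H](OCc1ccc(OC)cc1)C[C@@H](O[Si](C)(C)C(C)(C)C)CCC[C@H](O[Si](C)(C)C(C)(C)C)C[C@@H](O)C[C@@H]1CO1 | intermediate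
40 | fragment B (C24–C40 epoxide; 27,29,33-tris-OTBS; 35-OPMB) | CCCC[C@H](C)[C@H](OCc1ccc(OC)cc1)C[C@@H](O[Si](C)(C)C(C)(C)C)CCC[C@H](O[Si](C)(C)C(C)(C)C)C[C@@H](O[Si](C)(C)C(C)(C)C)C[C@@H]1CO1 | intermediate
41 | 1,3-dithiane | C1CSCSC1 | starting material
42 | 2-lithio-1,3-dithiane | [Li]C1SCCCS1 | intermediate
43 | 2-(tert-butyldimethylsilyl)-1,3-dithiane | C[Si](C)(C(C)(C)C)C1SCCCS1 | intermediate
44 | 2-lithio-2-(tert-butyldimethylsilyl)-1,3-dithiane | [Li]C1([Si](C)(C)C(C)(C)C)SCCCS1 | intermediate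
45 | lithium C21 alkoxide of the adduct of 44 and 6 (silicon still on C23) | C=CC[C@H](O[Si](C)(C)C(C)(C)C)CCC[C@@H](O[Li])CC1([Si](C)(C)C(C)(C)C)SCCCS1 | intermediate
46 | C23-lithiated dithiane after the silyl shift (O21 TBS) | C=CC[C@H](O[Si](C)(C)C(C)(C)C)CCC[C@@H](O[Si](C)(C)C(C)(C)C)CC1([Li])SCCCS1 | intermediate
47 | C15–C40 union product (C23 dithiane; O21 TBS; O25 H; 17,27,29,33-OTBS; 35-OPMB) | CCCC[C@H](C)[C@H](OCc1ccc(OC)cc1)C[C@@H](O[Si](C)(C)C(C)(C)C)CCC[C@H](O[Si](C)(C)C(C)(C)C)C[C@@H](O[Si](C)(C)C(C)(C)C)C[C@@H](O)CC1(SCCCS1)C[C@H](O[Si](C)(C)C(C)(C)C)CCC[C@@H](O[Si](C)(C)C(C)(C)C)CC=C | intermediate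
48 | C15–C40 hexa-silyl ether (O35 PMB) | CCCC[C@H](C)[C@H](OCc1ccc(OC)cc1)C[C@@H](O[Si](C)(C)C(C)(C)C)CCC[C@H](O[Si](C)(C)C(C)(C)C)C[C@@H](O[Si](C)(C)C(C)(C)C)C[C@@H](O[Si](C)(C)C(C)(C)C)CC1(SCCCS1)C[C@H](O[Si](C)(C)C(C)(C)C)CCC[C@@H](O[Si](C)(C)C(C)(C)C)CC=C | intermediate
49 | C35 alcohol of the C15–C40 chain | CCCC[C@H](C)[C@H](O)C[C@@H](O[Si](C)(C)C(C)(C)C)CCC[C@H](O[Si](C)(C)C(C)(C)C)C[C@@H](O[Si](C)(C)C(C)(C)C)C[C@@H](O[Si](C)(C)C(C)(C)C)CC1(SCCCS1)C[C@H](O[Si](C)(C)C(C)(C)C)CCC[C@@H](O[Si](C)(C)C(C)(C)C)CC=C | intermediate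
50 | mixed anhydride of 21 with 2,4,6-trichlorobenzoic acid | C=C[C@H](O[Si](C)(C)C(C)(C)C)CCC[C@@H](O[Si](C)(C)C(C)(C)C)CCC[C@@H](O[Si](C)(C)C(C)(C)C)C[C@@H](C)CC(=O)OC(=O)c1c(Cl)cc(Cl)cc1Cl | intermediate
51 | seco ester diene (O35 ester of 21; C23 dithiane) | CCCC[C@H](C)[C@H](OC(=O)C[C@H](C)C[C@H](O[Si](C)(C)C(C)(C)C)CCC[C@H](O[Si](C)(C)C(C)(C)C)CCC[C@@H](O[Si](C)(C)C(C)(C)C)C=C)C[C@@H](O[Si](C)(C)C(C)(C)C)CCC[C@H](O[Si](C)(C)C(C)(C)C)C[C@@H](O[Si](C)(C)C(C)(C)C)C[C@@H](O[Si](C)(C)C(C)(C)C)CC1(SCCCS1)C[C@H](O[Si](C)(C)C(C)(C)C)CCC[C@@H](O[Si](C)(C)C(C)(C)C)CC=C | intermediate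
52 | 36-membered lactone with C14=C15 and C23 dithiane (nine OTBS) | CCCC[C@H](C)[C@H]1C[C@@H](O[Si](C)(C)C(C)(C)C)CCC[C@H](O[Si](C)(C)C(C)(C)C)C[C@@H](O[Si](C)(C)C(C)(C)C)C[C@@H](O[Si](C)(C)C(C)(C)C)CC2(SCCCS2)C[C@H](O[Si](C)(C)C(C)(C)C)CCC[C@@H](O[Si](C)(C)C(C)(C)C)C/C=C/[C@H](O[Si](C)(C)C(C)(C)C)CCC[C@@H](O[Si](C)(C)C(C)(C)C)CCC[C@@H](O[Si](C)(C)C(C)(C)C)C[C@@H](C)CC(=O)O1 | intermediate
53 | saturated nona-silyl macrolactone | CCCC[C@H](C)[C@H]1C[C@@H](O[Si](C)(C)C(C)(C)C)CCC[C@H](O[Si](C)(C)C(C)(C)C)C[C@@H](O[Si](C)(C)C(C)(C)C)C[C@@H](O[Si](C)(C)C(C)(C)C)CCC[C@H](O[Si](C)(C)C(C)(C)C)CCC[C@@H](O[Si](C)(C)C(C)(C)C)CCC[C@H](O[Si](C)(C)C(C)(C)C)CCC[C@@H](O[Si](C)(C)C(C)(C)C)CCC[C@@H](O[Si](C)(C)C(C)(C)C)C[C@@H](C)CC(=O)O1 | intermediate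
54 | CNP0225459.2, (4R,6R,10R,14S,18S,22R,26S,28S,30S,34S,36R)-36-[(2S)-hexan-2-yl]-6,10,14,18,22,26,28,30,34-nonahydroxy-4-methyl-1-oxacyclohexatriacontan-2-one | CCCC[C@H](C)[C@H]1C[C@@H](O)CCC[C@H](O)C[C@@H](O)C[C@@H](O)CCC[C@H](O)CCC[C@@H](O)CCC[C@H](O)CCC[C@@H](O)CCC[C@@H](O)C[C@@H](C)CC(=O)O1 | target

Total step count: 42. Longest linear sequence: 24 steps, from 22 to 54 (steps 18–34 and 36–42).

**Steps most likely to fail**

Step 36 (three-component union). The first adduct may undergo the silyl shift too early, so that the relayed anion adds a second molecule of 6. The shift may also stay incomplete, or the relayed anion may be protonated before it opens the more hindered epoxide. The fallback is a stepwise union without the silyl relay, setting out from 41 and 6. 2-Lithio-1,3-dithiane 42 (n-BuLi, THF, −30 °C) opens 6 at C22 to give the hydroxy dithiane F1. TBSCl/imidazole converts it into the bis-silyl ether F2. Metalation of F2 at C23 (t-BuLi, THF/HMPA, −78 °C) and addition of 40 give 47, where the route is rejoined.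

Step 40 (ring-closing metathesis). The thioacetal sulfur may deactivate the ruthenium carbene, or oligomerisation may outrun closure of the large ring. The fallback removes sulfur before metathesis and the C23 oxygen afterwards, setting out from 51. Alkylative hydrolysis (MeI, CaCO3, MeCN/H2O, 40 °C) gives the diene ketone F3. Ring-closing metathesis under the conditions of step 40 gives the macrocyclic keto alkene F4. Hydrogenation (H2, Pt/C, EtOAc) gives the saturated ketone F5. Condensation with TsNHNH2 gives the tosylhydrazone F6, and its reduction with catecholborane followed by NaOAc·3H2O (hydrazone-to-methylene reduction) gives 53, where the route is rejoined.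

Step 38 (PMB removal beside the dithiane). The oxidant may attack the thioacetal, leading to sulfoxide formation or hydrolytic loss of the dithiane while the ether is cleaved. The fallback exchanges the O35 group before sulfur enters the molecule, setting out from 40. DDQ (CH2Cl2/pH 7 buffer) gives the hydroxy epoxide F7, and TESOTf/2,6-lutidine gives the triethylsilyl ether F8. The union of step 36 with 43 and 6 then gives the C25 alcohol F9, and TBSOTf/2,6-lutidine gives the fully silylated chain F10. PPTS in MeOH/CH2Cl2 at 0 °C cleaves only the triethylsilyl ether and gives 49, where the route is rejoined.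

Further compounds
F1 | step 36 | hydroxy dithiane, 2-substituted 1,3-dithiane from 42 and 6 (O21 H) | C=CC[C@H](O[Si](C)(C)C(C)(C)C)CCC[C@@H](O)CC1SCCCS1
F2 | step 36 | bis-silyl ether of F1 (O17, O21 TBS) | C=CC[C@H](O[Si](C)(C)C(C)(C)C)CCC[C@@H](O[Si](C)(C)C(C)(C)C)CC1SCCCS1
F3 | step 40 | diene ketone (C23 ketone analogue of 51) | CCCC[C@H](C)[C@H](OC(=O)C[C@H](C)C[C@H](O[Si](C)(C)C(C)(C)C)CCC[C@H](O[Si](C)(C)C(C)(C)C)CCC[C@@H](O[Si](C)(C)C(C)(C)C)C=C)C[C@@H](O[Si](C)(C)C(C)(C)C)CCC[C@H](O[Si](C)(C)C(C)(C)C)C[C@@H](O[Si](C)(C)C(C)(C)C)C[C@@H](O[Si](C)(C)C(C)(C)C)CC(=O)C[C@H](O[Si](C)(C)C(C)(C)C)CCC[C@@H](O[Si](C)(C)C(C)(C)C)CC=C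
F4 | step 40 | macrocyclic keto alkene (C23 ketone; C14=C15) | CCCC[C@H](C)[C@H]1C[C@@H](O[Si](C)(C)C(C)(C)C)CCC[C@H](O[Si](C)(C)C(C)(C)C)C[C@@H](O[Si](C)(C)C(C)(C)C)C[C@@H](O[Si](C)(C)C(C)(C)C)CC(=O)C[C@H](O[Si](C)(C)C(C)(C)C)CCC[C@@H](O[Si](C)(C)C(C)(C)C)C/C=C/[C@H](O[Si](C)(C)C(C)(C)C)CCC[C@@H](O[Si](C)(C)C(C)(C)C)CCC[C@@H](O[Si](C)(C)C(C)(C)C)C[C@@H](C)CC(=O)O1
F5 | step 40 | saturated macrocyclic C23 ketone | CCCC[C@H](C)[C@H]1C[C@@H](O[Si](C)(C)C(C)(C)C)CCC[C@H](O[Si](C)(C)C(C)(C)C)C[C@@H](O[Si](C)(C)C(C)(C)C)C[C@@H](O[Si](C)(C)C(C)(C)C)CC(=O)C[C@H](O[Si](C)(C)C(C)(C)C)CCC[C@@H](O[Si](C)(C)C(C)(C)C)CCC[C@H](O[Si](C)(C)C(C)(C)C)CCC[C@@H](O[Si](C)(C)C(C)(C)C)CCC[C@@H](O[Si](C)(C)C(C)(C)C)C[C@@H](C)CC(=O)O1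
F6 | step 40 | C23 tosylhydrazone of F5 | CCCC[C@H](C)[C@H]1C[C@@H](O[Si](C)(C)C(C)(C)C)CCC[C@H](O[Si](C)(C)C(C)(C)C)C[C@@H](O[Si](C)(C)C(C)(C)C)C[C@@H](O[Si](C)(C)C(C)(C)C)CC(=NNS(=O)(=O)c2ccc(C)cc2)C[C@H](O[Si](C)(C)C(C)(C)C)CCC[C@@H](O[Si](C)(C)C(C)(C)C)CCC[C@H](O[Si](C)(C)C(C)(C)C)CCC[C@@H](O[Si](C)(C)C(C)(C)C)CCC[C@@H](O[Si](C)(C)C(C)(C)C)C[C@@H](C)CC(=O)O1
F7 | step 38 | hydroxy epoxide (fragment B with O35 H) | CCCC[C@H](C)[C@H](O)C[C@@H](O[Si](C)(C)C(C)(C)C)CCC[C@H](O[Si](C)(C)C(C)(C)C)C[C@@H](O[Si](C)(C)C(C)(C)C)C[C@@H]1CO1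
F8 | step 38 | triethylsilyl ether of F7 (O35 TES) | CCCC[C@H](C)[C@H](O[Si](CC)(CC)CC)C[C@@H](O[Si](C)(C)C(C)(C)C)CCC[C@H](O[Si](C)(C)C(C)(C)C)C[C@@H](O[Si](C)(C)C(C)(C)C)C[C@@H]1CO1
F9 | step 38 | C25 alcohol, union product with O35 TES | CCCC[C@H](C)[C@H](O[Si](CC)(CC)CC)C[C@@H](O[Si](C)(C)C(C)(C)C)CCC[C@H](O[Si](C)(C)C(C)(C)C)C[C@@H](O[Si](C)(C)C(C)(C)C)C[C@@H](O)CC1(SCCCS1)C[C@H](O[Si](C)(C)C(C)(C)C)CCC[C@@H](O[Si](C)(C)C(C)(C)C)CC=C
F10 | step 38 | fully silylated chain (O35 TES; six OTBS) | CCCC[C@H](C)[C@H](O[Si](CC)(CC)CC)C[C@@H](O[Si](C)(C)C(C)(C)C)CCC[C@H](O[Si](C)(C)C(C)(C)C)C[C@@H](O[Si](C)(C)C(C)(C)C)C[C@@H](O[Si](C)(C)C(C)(C)C)CC1(SCCCS1)C[C@H](O[Si](C)(C)C(C)(C)C)CCC[C@@H](O[Si](C)(C)C(C)(C)C)CC=C
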